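Abbreviations: TBS = tert-butyldimethylsilyl, PMB = 4-methoxybenzyl. Atoms carry germacrane/elemane numbers (C1–C15) in every compound, open-chain ones included.

## Structural features

The target 34 is a cis-fused bicycle: a cyclohexane (ring B: C5, C6, C7, C8, C9, C10) shares its C7–C8 bond with an α-methylene-γ-butyrolactone (C7, C11, C12, O, C8, exocyclic C11=C13). All six carbons of ring B are stereogenic and contiguous: quaternary C10 (axial methyl C14, equatorial vinyl C1=C2), C5 (2-propenyl unit C4(=C3)–C15H2OH), C6 (equatorial hydroxyl), C7, C8 (axial lactone oxygen) and C9 (equatorial isobutyrate). The fragile groups are the methylene lactone (conjugate acceptor, polymerisable), the isobutyrate next to the lactone oxygen (acyl shift), the 6-hydroxyl, which under base can take over the lactone carbonyl, and the allylic primary alcohol. The real difficulty is the quaternary C10 wedged between C5 and C9, with vinyl and propenyl trans. These two groups form a 1,5-diene, C2=C1–C10–C5–C4=C3, whose central σ-bond is the ring bond C5–C10. Reconnecting C2 to C3 while opening C5–C10 leads back to a cyclodeca-1(10),4-diene lactone in which C6–C9 are untouched. Six stereocentres are thereby reduced to four (C6–C9) plus two ring-trans alkene geometries.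

## Logic of the disconnections

34 is traced to 33 by cutting the two O–Si bonds at O6 and O15. The hydroxyls stay masked through the thermolysis and are freed only when no transannular 1,5-diene is left. The forward step must be non-basic so that the isobutyrate, the lactone and the methylene group are spared.

33 is traced to 32 by opening C5–C10 and joining C2 to C3. This removes ring B, the quaternary C10 and C5, and leaves a ten-membered ring with two trisubstituted alkenes. The forward step needs a chair transition state from one crossed conformer, and it is reversible.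

32 is traced to 29 by cutting C7–C8 and the lactone bond C12–O8. Both ring alkenes are then already in place, so the ring closure creates no alkene, only C7 and C8. It must be run at high dilution and relies on C6 and C9 for facial control.

29 is traced through 28 to 27 by adjusting C8 from aldehyde to PMB ether. The sensitive α-acyloxy aldehyde is thus made last, under neutral conditions.

27 is traced through 26 and 25 to 24 and then to 22. C11–C13 is cut (C13 from 10), and the C7=C11 alkene is traced to an alkyne by removing H from C7 and iodine from C11. The propargylic hydroxyl at C6 must direct a trans addition so that C6 ends up cis to C13.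

22 is traced to 20 and 21 by cutting C6–C7. One piece supplies C7, C11 and C12, and the same step must set C6 by catalyst control.

20 is traced through 18 and 17 to 16 and 19 by cutting the ester bond at O9 and lowering C6 to the ester level. The last hydride reduction of an ester therefore has to precede acylation.

16 is traced through 15 and 14 to 9 and 12 by cutting C8–C9, and 12 to 10 and 11. C9 is then set by reagent-controlled reduction of 15.

9 is traced to 7 by removing the oxygen at C9. The forward oxidation must select the E-methyl group of the electron-rich alkene.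

7 is traced to 4 and 5 by cutting C3–C4, and 4 to 1 and 2 by cutting C5–C6. The forward syn addition fixes the C4=C5 geometry.

## Other disconnections considered

Alternative 1: The cut is C7–C11 together with the C6–O bond, on a cyclohex-6-ene that already carries C5, C8, C9 and C10. In the forward step bromoacetal A1 is reduced with Bu3SnH under air. The C11 radical closes 5-exo onto C7, the C6 radical captures O2, and PPh3 reduction gives lactol ether A2.
- In its favour: the tether guarantees cis fusion, C6 and C7 are set together, and ring B is present from the start. There is no macrocyclisation and no thermal equilibrium; on these points it is better than the chosen plan.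
- Against it: A2 lacks C13 and the lactone carbonyl. Acetal hydrolysis, oxidation and α-methylenation under enolising conditions must follow, with the isobutyrate at risk. Oxygen capture competes with hydrogen transfer from the tin hydride.
- Comparison: the main burden is moved to A1, whose quaternary C10 next to C5 and C9 must be built enantioselectively. The chosen plan obtains C5 and C10 from alkene geometry. The mechanism is a radical chain against a concerted shift. Step economy after the key step is worse.

Alternative 2: The cuts are C1–C10 and C4–C5; ring A is to be cleaved later at C2=C3. In the forward step quinone A3 adds diene A4 under a chiral cationic oxazaborolidine Lewis acid to give cis-decalin A5.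
- In its favour: C10 is set by catalysis in the first step, and ring B arrives oxygenated at C6, C8 and C9. The step is convergent and scalable. In setting C10 early it is the equal or the better of the chosen plan.
- Against it: A5 has C14 and H5 on the same face, whereas 34 needs them trans, so C5 must be epimerised through the C6 carbonyl. The C4 centre is spent. Cleaving C2=C3 and turning both termini into alkenes takes several steps. Ring B still needs two controlled carbonyl reductions, loss of the methoxy group, the whole C11–C13 lactone and the isobutyrate.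
- Comparison: a cycloaddition builds the skeleton early but leaves most functional-group work. Step economy is clearly worse.

Alternative 3: The cut is C7–C8 of ring B with the lactone C–O bond, on the elemane stage. In the forward step CrCl2 converts the bromomethyl enoate of A6 into an allylchromium that adds to the C8 aldehyde; lactonisation gives A7, which is the same compound as 33.
- In its favour: a six-membered closure is kinetically easier than the ten-membered closure of step 18 and needs no high dilution. There is no Cope equilibrium, and A7 is one step from 34. On these points it is better.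
- Equal: the reaction type is the same as in step 18.
- Against it: A6 must already hold C5 and quaternary C10 between C6 and C9 in an open chain. That is four contiguous centres under acyclic control, and the aldehyde sits next to the quaternary carbon.
- Comparison: the chosen plan pays with a harder ring closure and a reversible last C–C step, but gets C5 and C10 without extra steps. Overall step economy is probably equal or slightly in favour of the chosen plan.

Key step: step 19

Remark 1: a chain made from a homoprenyl unit, a four-carbon alkynoate, one carbon for C8 and a three-carbon acrylate would hold fourteen skeletal carbons and bond C11 directly to C6; C7 has no source there, so here C7, C11 and C12 come from 21 and C13 from 10.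

Remark 2: target and rearrangement precursor agree atom by atom (6α-O, 7α-H, 8β-O, 9β-O; both ring alkenes ring-trans, leading to 10β-methyl and 5α-H), so neither structure needs correction; the CIP letter of C7 changes from S to R on silylation of O6 without any change in space.

Remark 3: the sense of induction of the ProPhenol ligand in step 11 is assumed; the antipodal ligand is used if the opposite sense is found.

Remark 4: the rearrangement is run on the 6,15-bis-silyl ether 32, not on the free diol. This keeps O6 from attacking the lactone at 200 °C and keeps desilylation reagents away from the acid-sensitive cyclodecadiene.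

## Steps

Step 1
Reactants: 1 tert-butyldimethyl(prop-2-yn-1-yloxy)silane; 2 methyl chloroformate
Product: 4 methyl 4-(TBSO)but-2-ynoate, via lithium acetylide 3 (not isolated)
Conditions: n-BuLi, THF, −78 °C; then 2, −78 → 0 °C
Reagents that add atoms: none
Why: Deprotonation of the terminal alkyne and C-acylation of the acetylide with the chloroformate is a standard ynoate synthesis and forms C5–C6.

Step 2
Reactants: 5 5-bromo-2-methylpent-2-ene; 4 methyl 4-(TBSO)but-2-ynoate
Product: 7 methyl (2Z)-3-(TBSOCH2)-7-methylocta-2,6-dienoate, via Grignard reagent 6 (not isolated)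
Conditions: Mg, THF, rt; CuBr·SMe2 (1 equiv), THF, −78 °C; then 4, −78 °C; sat. NH4Cl at −78 °C
Reagents that add atoms: none
Why: Syn carbocupration (conjugate addition of the Grignard-derived alkylcopper to the ynoate) forms C3–C4; cold protonation before the alkenylcopper can equilibrate puts C3 cis to H5, which is the ring-trans C4=C5 geometry.

Step 3
Reactants: 7 methyl (2Z)-3-(TBSOCH2)-7-methylocta-2,6-dienoate
Product: 9 methyl (2Z,6E)-3-(TBSOCH2)-7-methyl-8-oxoocta-2,6-dienoate, via allylic alcohol 8 (not isolated)
Conditions: SeO2 (0.5 equiv), t-BuOOH, salicylic acid (cat.), CH2Cl2, rt; filter; MnO2, CH2Cl2, rt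
Reagents that add atoms: selenium dioxide, O=[Se]=O (transfers the oxygen atom); tert-butyl hydroperoxide, CC(C)(C)OO (restores it)
Why: Riley oxidation (ene reaction, then [2,3]-shift) attacks the electron-rich trisubstituted alkene at its E-methyl group, the enoate alkene being deactivated; MnO2 converges alcohol 8 and any enal on the (E)-enal, which fixes the ring-trans C1=C10 geometry.

Step 4
Reactants: 10 (tributylstannyl)methanol; 11 4-methoxybenzyl chloride
Product: 12 tributyl{[(4-methoxybenzyl)oxy]methyl}stannane
Conditions: NaH, Bu4NI (cat.), THF/DMF, 0 °C → rt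
Reagents that add atoms: none
Why: Williamson etherification of the primary alkoxide with the benzylic chloride gives the precursor of the alkoxymethyl anion.

Step 5
Reactants: 12 tributyl{[(4-methoxybenzyl)oxy]methyl}stannane; 9 methyl (2Z,6E)-3-(TBSOCH2)-7-methyl-8-oxoocta-2,6-dienoate
Product: 14 methyl (2Z,6E)-3-(TBSOCH2)-8-hydroxy-9-(PMBO)-7-methylnona-2,6-dienoate (racemic at C9 of the skeleton), via alkoxymethyllithium 13 (not isolated)
Conditions: 12, n-BuLi, THF, −78 °C; then 9, −78 °C; sat. NH4Cl
Reagents that add atoms: none
Why: Tin–lithium exchange gives the α-alkoxymethyllithium, which adds 1,2 to the aldehyde far faster than to the conjugated ester at −78 °C and forms C8–C9; the missing stereocontrol is supplied in the next two steps.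

Step 6
Reactants: 14 racemic allylic alcohol
Product: 15 methyl (2Z,6E)-3-(TBSOCH2)-9-(PMBO)-7-methyl-8-oxonona-2,6-dienoate
Conditions: MnO2 (excess), CH2Cl2, rt
Reagents that add atoms: none
Why: MnO2 oxidises the secondary allylic alcohol selectively to the enone; ethers and ester are inert.

Step 7
Reactants: 15 enone
Product: 16 methyl (2Z,6E,8R)-3-(TBSOCH2)-8-hydroxy-9-(PMBO)-7-methylnona-2,6-dienoate
Conditions: (R)-2-methyl-CBS-oxazaborolidine (0.2 equiv), catecholborane, toluene, −78 °C
Reagents that add atoms: none
Why: Corey–Bakshi–Shibata reduction with the alkenyl group as the large and CH2OPMB as the small substituent should deliver hydride to the face that gives the 9R carbinol; the enoate and the alkenes are left alone at −78 °C.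

Step 8
Reactants: 16 (8R)-hydroxy ester
Product: 17 (2Z,6E,8R)-3-(TBSOCH2)-9-(PMBO)-7-methylnona-2,6-diene-1,8-diol
Conditions: i-Bu2AlH (3.5 equiv), CH2Cl2, −78 °C; aq. potassium sodium tartrate
Reagents that add atoms: none
Why: i-Bu2AlH reduces the conjugated methyl ester to the allylic alcohol without touching the alkene geometry; this is the last ester reduction and precedes acylation.

Step 9
Reactants: 17 diol
Product: 18 (2Z,6E,8R)-3-(TBSOCH2)-8-hydroxy-9-(PMBO)-7-methylnona-2,6-dienal
Conditions: TEMPO (0.1 equiv), PhI(OAc)2 (1.1 equiv), CH2Cl2, rt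
Reagents that add atoms: none
Why: The oxoammonium oxidation is selective for the primary allylic alcohol over the hindered secondary one and is near neutral, so the (Z)-enal should not isomerise.

Step 10
Reactants: 18 hydroxy enal; 19 isobutyryl chloride
Product: 20 (2R,3E,7Z)-7-(TBSOCH2)-1-(PMBO)-3-methyl-9-oxonona-3,7-dien-2-yl 2-methylpropanoate
Conditions: 19 (1.5 equiv), pyridine, CH2Cl2, 0 °C
Reagents that add atoms: none
Why: Acylation of the secondary allylic alcohol with the acid chloride; pyridine without a nucleophilic catalyst is used so that conjugate addition–elimination does not scramble the enal geometry.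

Step 11
Reactants: 20 enal isobutyrate; 21 methyl propiolate
Product: 22 methyl (4R,5Z,9E,11R)-6-(TBSOCH2)-4-hydroxy-12-(PMBO)-10-methyl-11-(isobutyryloxy)dodeca-5,9-dien-2-ynoate
Conditions: (S,S)-ProPhenol (0.2 equiv), Ph3PO (0.4 equiv), Me2Zn (3 equiv), 21 (3 equiv), toluene, 4 °C
Reagents that add atoms: none
Why: Catalytic asymmetric zinc alkynylide addition to the enal under the dinuclear zinc–ProPhenol catalyst forms C6–C7 and sets C6 (R) by catalyst control; C7, C11 and C12 arrive together.

Step 12
Reactants: 22 γ-hydroxy ynoate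
Product: 24 methyl (2Z,4R,5Z,9E,11R)-6-(TBSOCH2)-4-hydroxy-2-iodo-12-(PMBO)-10-methyl-11-(isobutyryloxy)dodeca-2,5,9-trienoate, via vinylalanate 23 (not isolated)
Conditions: NaAlH2(OCH2CH2OMe)2 (2 equiv), THF, −72 °C; then I2, −72 → −20 °C; aq. Na2S2O3
Reagents that add atoms: iodine, II
Why: Alkoxide-directed trans-hydroalumination puts hydride on C7 and aluminium on C11 in the five-membered alanate, and iodinolysis with retention leaves iodine cis to C6; at −72 °C the hindered isobutyrate and the conjugated ester should survive.

Step 13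
Reactants: 24 iodo hydroxy enoate
Product: 25 methyl (2Z,4R,5Z,9E,11R)-4-(TBSO)-6-(TBSOCH2)-2-iodo-12-(PMBO)-10-methyl-11-(isobutyryloxy)dodeca-2,5,9-trienoate
Conditions: t-BuMe2SiOTf, 2,6-lutidine, CH2Cl2, −78 °C
Reagents that add atoms: tert-butyldimethylsilyl trifluoromethanesulfonate, CC(C)(C)[Si](C)(C)OS(=O)(=O)C(F)(F)F
Why: Silylation of the hindered bis-allylic alcohol with the silyl triflate; the bulky ether later shields one face of the allylchromium and protects O6 in the thermolysis.

Step 14
Reactants: 25 iodide; 10 (tributylstannyl)methanol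
Product: 26 methyl (2E,4R,5Z,9E,11R)-4-(TBSO)-6-(TBSOCH2)-2-(hydroxymethyl)-12-(PMBO)-10-methyl-11-(isobutyryloxy)dodeca-2,5,9-trienoate
Conditions: Pd2(dba)3 (5 mol %), AsPh3, CuI (cat.), NMP, rt → 40 °C
Reagents that add atoms: none
Why: Stille coupling of the α-iodoenoate with the hydroxymethylstannane forms C11–C13 with retention of alkene geometry; the mild arsine/copper protocol keeps zerovalent palladium from ionising the allylic isobutyrate.

Step 15
Reactants: 26 allylic alcohol
Product: 27 methyl (2Z,4R,5Z,9E,11R)-2-(bromomethyl)-4-(TBSO)-6-(TBSOCH2)-12-(PMBO)-10-methyl-11-(isobutyryloxy)dodeca-2,5,9-trienoate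
Conditions: CBr4, PPh3, 2,6-lutidine, CH2Cl2, −20 → 0 °C
Reagents that add atoms: tetrabromomethane, BrC(Br)(Br)Br
Why: Appel reaction converts the primary allylic alcohol into the bromide by SN2 displacement, so the geometry (C6 cis to CH2Br) is kept.

Step 16
Reactants: 27 PMB ether
Product: 28 methyl (2Z,4R,5Z,9E,11R)-2-(bromomethyl)-4-(TBSO)-6-(TBSOCH2)-12-hydroxy-10-methyl-11-(isobutyryloxy)dodeca-2,5,9-trienoate
Conditions: DDQ (1.3 equiv), CH2Cl2/pH 7 phosphate buffer, 0 °C
Reagents that add atoms: none
Why: Oxidative cleavage of the 4-methoxybenzyl ether by DDQ is neutral, so the silyl ethers, the allylic bromide and the neighbouring isobutyrate should stay in place.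

Step 17
Reactants: 28 primary alcohol
Product: 29 methyl (2Z,4R,5Z,9E,11R)-2-(bromomethyl)-4-(TBSO)-6-(TBSOCH2)-10-methyl-11-(isobutyryloxy)-12-oxododeca-2,5,9-trienoate
Conditions: Dess–Martin periodinane, NaHCO3, CH2Cl2, 0 °C → rt; used at once
Reagents that add atoms: none
Why: Dess–Martin oxidation under bicarbonate buffer gives the α-acyloxy aldehyde without epimerising C9 or moving the C1=C10 alkene into conjugation.

Step 18
Reactants: 29 bromo aldehyde
Product: 32 (6R,7R,8S,9R)-6α,15-bis(TBSO)-9β-(isobutyryloxy)germacra-1(10),4,11(13)-trien-8β,12-olide (both ring alkenes ring-trans), via allylchromium 30 (not isolated), via hydroxy ester 31 (not isolated)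
Conditions: CrCl2 (10 equiv), THF/DMF, 0.002 M, slow addition of 29 over 12 h, rt; sat. NH4Cl
Reagents that add atoms: none
Why: Divalent chromium inserts into the allylic bromide and the (Z)-allylchromium adds through C7 to the C8 aldehyde in a chair-like Nozaki–Hiyama–Kishi-type allylation, closing the ten-membered ring at high dilution. Attack anti to the C6 silyloxy group (A(1,3)-minimised conformer), the Z-allyl chair with C9 equatorial (7,8-syn) and the Felkin–Anh preference at C9 all point to the required C7 and C8 configuration; the chromium alkoxide of 31 then closes the cis-fused lactone on the adjacent methyl ester.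

Step 19
Reactants: 32 germacranolide bis-silyl ether
Product: 33 (5S,6R,7R,8S,9R,10S)-6α,15-bis(TBSO)-9β-(isobutyryloxy)elema-1,3,11(13)-trien-8β,12-olide
Conditions: degassed o-xylene (0.01 M), BHT (cat.), sealed tube, 200 °C, 3 h; recovered 32 heated again
Reagents that add atoms: none
Why: Thermal Cope rearrangement: a concerted suprafacial [3,3]-sigmatropic shift in which C5–C10 forms while C2–C3 breaks; the closest known case is the contraction of germacra-1(10),4-dienolides to elemanolides. Ring B (C5–C10) closes by transannular bonding of the two alkene termini inside the ten-membered ring as the macrocycle opens, through a chair transition state of the crossed conformer. C10 and C5 are the new stereocentres: their relative configuration (C14 anti to H5, vinyl trans to propenyl) is dictated by the two ring-trans alkene geometries in the chair. Their absolute sense is dictated by C6–C9, because only one crossed conformer keeps the C6 silyloxy group, the C7–C11 bond and the C9 isobutyrate pseudo-equatorial. The selectivity needed is chair over boat and this conformer over its ring-flipped partner; the bulky C6 silyl ether and the cis-lactone both reinforce it. The change is an equilibrium that release of medium-ring strain and of the A(1,3) interaction between C15 and C6 should tilt toward 33, and unchanged 32 is separated and heated again. Silyl protection keeps O6 from attacking the lactone carbonyl at 200 °C, and BHT suppresses radical polymerisation of the methylene lactone.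

Step 20
Reactants: 33 elemanolide bis-silyl ether
Product: 34 (5S,6R,7S,8S,9R,10S)-6α,15-dihydroxy-9β-(isobutyryloxy)elema-1,3,11(13)-trien-8β,12-olide (target)
Conditions: HF·pyridine, pyridine, THF, 0 °C → rt
Reagents that add atoms: none
Why: Fluoride cleavage of both silyl ethers under buffered, non-basic conditions; the elemanolide has no transannular diene left, and the absence of base avoids isobutyrate migration, lactone transfer to O6 and conjugate addition to the methylene lactone.

## Compound list

1 | tert-butyldimethyl(prop-2-yn-1-yloxy)silane | C#CCO[Si](C)(C)C(C)(C)C | starting material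
2 | methyl chloroformate | COC(Cl)=O | starting material
3 | 3-(TBSO)prop-1-yn-1-yllithium (not isolated) | [Li]C#CCO[Si](C)(C)C(C)(C)C | intermediate
4 | methyl 4-{[tert-butyl(dimethyl)silyl]oxy}but-2-ynoate | COC(=O)C#CCO[Si](C)(C)C(C)(C)C | intermediate
5 | 5-bromo-2-methylpent-2-ene | CC(C)=CCCBr | starting material
6 | (4-methylpent-3-en-1-yl)magnesium bromide (not isolated) | CC(C)=CCC[Mg]Br | intermediate
7 | methyl (2Z)-3-({[tert-butyl(dimethyl)silyl]oxy}methyl)-7-methylocta-2,6-dienoate | CC(C)=CCC/C(CO[Si](C)(C)C(C)(C)C)=C/C(=O)OC | intermediate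
8 | methyl (2Z,6E)-3-(TBSOCH2)-8-hydroxy-7-methylocta-2,6-dienoate (not isolated) | OC/C(C)=C/CC/C(CO[Si](C)(C)C(C)(C)C)=C/C(=O)OC | intermediate
9 | methyl (2Z,6E)-3-(TBSOCH2)-7-methyl-8-oxoocta-2,6-dienoate | O=C/C(C)=C/CC/C(CO[Si](C)(C)C(C)(C)C)=C/C(=O)OC | intermediate
10 | (tributylstannyl)methanol | CCCC[Sn](CCCC)(CCCC)CO | starting material
11 | 4-methoxybenzyl chloride | COc1ccc(CCl)cc1 | starting material
12 | tributyl{[(4-methoxybenzyl)oxy]methyl}stannane | CCCC[Sn](CCCC)(CCCC)COCc1ccc(OC)cc1 | intermediate
13 | {[(4-methoxybenzyl)oxy]methyl}lithium (not isolated) | [Li]COCc1ccc(OC)cc1 | intermediate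
14 | methyl (2Z,6E)-3-(TBSOCH2)-8-hydroxy-9-(PMBO)-7-methylnona-2,6-dienoate, racemic at the carbinol | COc1ccc(COCC(O)/C(C)=C/CC/C(CO[Si](C)(C)C(C)(C)C)=C/C(=O)OC)cc1 | intermediate
15 | methyl (2Z,6E)-3-(TBSOCH2)-9-(PMBO)-7-methyl-8-oxonona-2,6-dienoate | COc1ccc(COCC(=O)/C(C)=C/CC/C(CO[Si](C)(C)C(C)(C)C)=C/C(=O)OC)cc1 | intermediate
16 | methyl (2Z,6E,8R)-3-(TBSOCH2)-8-hydroxy-9-(PMBO)-7-methylnona-2,6-dienoate | COc1ccc(COC[C@H](O)/C(C)=C/CC/C(CO[Si](C)(C)C(C)(C)C)=C/C(=O)OC)cc1 | intermediate
17 | (2Z,6E,8R)-3-(TBSOCH2)-9-(PMBO)-7-methylnona-2,6-diene-1,8-diol | COc1ccc(COC[C@H](O)/C(C)=C/CC/C(CO[Si](C)(C)C(C)(C)C)=C/CO)cc1 | intermediate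
18 | (2Z,6E,8R)-3-(TBSOCH2)-8-hydroxy-9-(PMBO)-7-methylnona-2,6-dienal | COc1ccc(COC[C@H](O)/C(C)=C/CC/C(CO[Si](C)(C)C(C)(C)C)=C/C=O)cc1 | intermediate
19 | isobutyryl chloride (2-methylpropanoyl chloride) | CC(C)C(Cl)=O | starting material
20 | (2R,3E,7Z)-7-(TBSOCH2)-1-(PMBO)-3-methyl-9-oxonona-3,7-dien-2-yl 2-methylpropanoate | COc1ccc(COC[C@H](OC(=O)C(C)C)/C(C)=C/CC/C(CO[Si](C)(C)C(C)(C)C)=C/C=O)cc1 | intermediate
21 | methyl propiolate | C#CC(=O)OC | starting material
22 | methyl (4R,5Z,9E,11R)-6-(TBSOCH2)-4-hydroxy-12-(PMBO)-10-methyl-11-[(2-methylpropanoyl)oxy]dodeca-5,9-dien-2-ynoate | COC(=O)C#C[C@H](O)/C=C(/CC/C=C(C)/[C@H](COCc1ccc(OC)cc1)OC(=O)C(C)C)CO[Si](C)(C)C(C)(C)C | intermediate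
23 | sodium bis(2-methoxyethoxy)aluminate of 22, aluminium bound to O6 and C11 in a five-membered ring (not isolated) | [Na+].COCCO[Al-]1(OCCOC)O[C@H](/C=C(/CC/C=C(C)/[C@H](COCc2ccc(OC)cc2)OC(=O)C(C)C)CO[Si](C)(C)C(C)(C)C)C=C1C(=O)OC | intermediate
24 | methyl (2Z,4R,5Z,9E,11R)-6-(TBSOCH2)-4-hydroxy-2-iodo-12-(PMBO)-10-methyl-11-[(2-methylpropanoyl)oxy]dodeca-2,5,9-trienoate | COC(=O)/C(I)=C/[C@H](O)/C=C(/CC/C=C(C)/[C@H](COCc1ccc(OC)cc1)OC(=O)C(C)C)CO[Si](C)(C)C(C)(C)C | intermediate
25 | 4-O-TBS ether of 24 | COC(=O)/C(I)=C/[C@H](O[Si](C)(C)C(C)(C)C)/C=C(/CC/C=C(C)/[C@H](COCc1ccc(OC)cc1)OC(=O)C(C)C)CO[Si](C)(C)C(C)(C)C | intermediate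
26 | methyl (2E,4R,5Z,9E,11R)-4-(TBSO)-6-(TBSOCH2)-2-(hydroxymethyl)-12-(PMBO)-10-methyl-11-[(2-methylpropanoyl)oxy]dodeca-2,5,9-trienoate | COC(=O)/C(CO)=C/[C@H](O[Si](C)(C)C(C)(C)C)/C=C(/CC/C=C(C)/[C@H](COCc1ccc(OC)cc1)OC(=O)C(C)C)CO[Si](C)(C)C(C)(C)C | intermediate
27 | methyl (2Z,4R,5Z,9E,11R)-2-(bromomethyl)-4-(TBSO)-6-(TBSOCH2)-12-(PMBO)-10-methyl-11-[(2-methylpropanoyl)oxy]dodeca-2,5,9-trienoate | COC(=O)/C(CBr)=C/[C@H](O[Si](C)(C)C(C)(C)C)/C=C(/CC/C=C(C)/[C@H](COCc1ccc(OC)cc1)OC(=O)C(C)C)CO[Si](C)(C)C(C)(C)C | intermediate
28 | 12-hydroxy compound from 27 (PMB removed) | COC(=O)/C(CBr)=C/[C@H](O[Si](C)(C)C(C)(C)C)/C=C(/CC/C=C(C)/[C@H](CO)OC(=O)C(C)C)CO[Si](C)(C)C(C)(C)C | intermediate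
29 | methyl (2Z,4R,5Z,9E,11R)-2-(bromomethyl)-4-(TBSO)-6-(TBSOCH2)-10-methyl-11-[(2-methylpropanoyl)oxy]-12-oxododeca-2,5,9-trienoate | COC(=O)/C(CBr)=C/[C@H](O[Si](C)(C)C(C)(C)C)/C=C(/CC/C=C(C)/[C@H](C=O)OC(=O)C(C)C)CO[Si](C)(C)C(C)(C)C | intermediate
30 | allylchromium dichloride from 29, trivalent chromium on C13 (not isolated) | COC(=O)/C(C[Cr](Cl)Cl)=C/[C@H](O[Si](C)(C)C(C)(C)C)/C=C(/CC/C=C(C)/[C@H](C=O)OC(=O)C(C)C)CO[Si](C)(C)C(C)(C)C | intermediate
31 | methyl (6R,7R,8S,9R)-6,15-bis(TBSO)-8-hydroxy-9-(isobutyryloxy)germacra-1(10),4,11(13)-trien-12-oate, ring alkenes ring-trans (not isolated) | C/C1=C\CC/C(CO[Si](C)(C)C(C)(C)C)=C/[C@@H](O[Si](C)(C)C(C)(C)C)[C@H](C(=C)C(=O)OC)[C@H](O)[C@@H]1OC(=O)C(C)C | intermediate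
32 | (6R,7R,8S,9R)-6α,15-bis(TBSO)-9β-(isobutyryloxy)germacra-1(10),4,11(13)-trien-8β,12-olide, ring alkenes ring-trans | C/C1=C\CC/C(CO[Si](C)(C)C(C)(C)C)=C/[C@@H](O[Si](C)(C)C(C)(C)C)[C@@H]2C(=C)C(=O)O[C@@H]2[C@@H]1OC(=O)C(C)C | intermediate
33 | (5S,6R,7R,8S,9R,10S)-6α,15-bis(TBSO)-9β-(isobutyryloxy)elema-1,3,11(13)-trien-8β,12-olide | C=C[C@@]1(C)[C@H](C(=C)CO[Si](C)(C)C(C)(C)C)[C@@H](O[Si](C)(C)C(C)(C)C)[C@@H]2C(=C)C(=O)O[C@@H]2[C@@H]1OC(=O)C(C)C | intermediate
34 | (3aS,4R,5S,6S,7R,7aS)-6-ethenyl-4-hydroxy-5-(3-hydroxyprop-1-en-2-yl)-6-methyl-3-methylidene-2-oxooctahydro-1-benzofuran-7-yl 2-methylpropanoate | C=C[C@@]1(C)[C@H](C(=C)CO)[C@@H](O)[C@@H]2C(=C)C(=O)O[C@@H]2[C@@H]1OC(=O)C(C)C | target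

## Step count and least certain steps

Total step count: 20. Longest linear sequence: 19 (steps 1–3 and 5–20); step 4 is a side branch.

Step 19 (key step). The most likely failure is incomplete conversion, because the shift is reversible and the two bulky silyl groups may hold the equilibrium short of the elemane side; slow radical polymerisation of the methylene lactone at 200 °C is the second risk. Fallback: starting from 32, both silyl ethers are removed first with buffered HF·pyridine to give the dihydroxy germacranolide F1, and this less congested diol is rearranged thermally; the product of that rearrangement is 34 itself.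

Step 18. The most likely failure is poor facial selectivity in the macrocyclic transition state, where ring strain can override the three open-chain preferences and deliver the C8 epimer; oligomerisation and acyl shift from O9 to O8 at the alkoxide stage are further risks. Fallback: if the closure of 29 gives the 8-epimeric hydroxy ester F2 (a 7,8-anti adduct, which should lactonise slowly), its methyl ester is cleaved selectively with Me3SnOH to the seco acid F3. The lactone is then closed by a Mitsunobu reaction (PPh3, diisopropyl azodicarboxylate) with inversion at C8, which returns the route to 32.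

Step 12. The most likely failure is competing hydride attack on the isobutyrate or the conjugated ester before the directed hydroalumination is complete. Fallback: starting from 18, O9 is masked as the triethylsilyl ether F4. Alkynylation as in step 11 gives the propargylic alcohol F5, hydroalumination–iodination gives the iodo alcohol F6, and silylation of O6 gives the bis-silyl ether F7. The triethylsilyl group is then removed selectively (PPTS, MeOH, 0 °C) to the 9-hydroxy compound F8, and acylation with 19 returns the route to 25.

Step 11. The most likely failure is insufficient diastereoselectivity with this β,β-disubstituted enal, or the opposite sense of induction. Fallback: starting from 20, the lithium acetylide of 21 is added at −78 °C to give the propargylic alcohol F9 as a mixture of C6 epimers. This is oxidised with Dess–Martin periodinane to the ynone F10. A Midland reduction with the Alpine-Borane enantiomer that gives the 6R carbinol returns the route to 22.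

Step 3. The most likely failure is low conversion with over-oxidation, or attack at the allylic CH2 group instead of the E-methyl group. Fallback: starting from 4, but-3-enylmagnesium bromide and CuBr·SMe2 give the terminal alkene F11. Cross-metathesis of F11 with methacrolein (second-generation Hoveyda–Grubbs catalyst) forms the (E)-2-methyl enal and returns the route to 9.

## Further compounds

F1 | step 19 | 6α,15-dihydroxy-9β-(isobutyryloxy)germacra-1(10),4,11(13)-trien-8β,12-olide | C/C1=C\CC/C(CO)=C/[C@@H](O)[C@@H]2C(=C)C(=O)O[C@@H]2[C@@H]1OC(=O)C(C)C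
F2 | step 18 | 8-epimer of hydroxy ester 31 | C/C1=C\CC/C(CO[Si](C)(C)C(C)(C)C)=C/[C@@H](O[Si](C)(C)C(C)(C)C)[C@H](C(=C)C(=O)OC)[C@@H](O)[C@@H]1OC(=O)C(C)C
F3 | step 18 | seco acid from F2 | C/C1=C\CC/C(CO[Si](C)(C)C(C)(C)C)=C/[C@@H](O[Si](C)(C)C(C)(C)C)[C@H](C(=C)C(=O)O)[C@@H](O)[C@@H]1OC(=O)C(C)C
F4 | step 12 | 8-O-triethylsilyl ether of 18 | COc1ccc(COC[C@H](O[Si](CC)(CC)CC)/C(C)=C/CC/C(CO[Si](C)(C)C(C)(C)C)=C/C=O)cc1
F5 | step 12 | analogue of 22 with triethylsilyloxy in place of isobutyryloxy | COC(=O)C#C[C@H](O)/C=C(/CC/C=C(C)/[C@H](COCc1ccc(OC)cc1)O[Si](CC)(CC)CC)CO[Si](C)(C)C(C)(C)C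
F6 | step 12 | analogue of 24 with triethylsilyloxy in place of isobutyryloxy | COC(=O)/C(I)=C/[C@H](O)/C=C(/CC/C=C(C)/[C@H](COCc1ccc(OC)cc1)O[Si](CC)(CC)CC)CO[Si](C)(C)C(C)(C)C
F7 | step 12 | analogue of 25 with triethylsilyloxy in place of isobutyryloxy | COC(=O)/C(I)=C/[C@H](O[Si](C)(C)C(C)(C)C)/C=C(/CC/C=C(C)/[C@H](COCc1ccc(OC)cc1)O[Si](CC)(CC)CC)CO[Si](C)(C)C(C)(C)C
F8 | step 12 | analogue of 25 with free hydroxyl in place of isobutyryloxy | COC(=O)/C(I)=C/[C@H](O[Si](C)(C)C(C)(C)C)/C=C(/CC/C=C(C)/[C@H](COCc1ccc(OC)cc1)O)CO[Si](C)(C)C(C)(C)C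
F9 | step 11 | 22 as a mixture of epimers at the propargylic carbinol | COC(=O)C#CC(O)/C=C(/CC/C=C(C)/[C@H](COCc1ccc(OC)cc1)OC(=O)C(C)C)CO[Si](C)(C)C(C)(C)C
F10 | step 11 | ynone from F9 | COC(=O)C#CC(=O)/C=C(/CC/C=C(C)/[C@H](COCc1ccc(OC)cc1)OC(=O)C(C)C)CO[Si](C)(C)C(C)(C)C
F11 | step 3 | methyl (2Z)-3-(TBSOCH2)hepta-2,6-dienoate | C=CCC/C(CO[Si](C)(C)C(C)(C)C)=C/C(=O)OC
A1 | alternative 1 | cyclohex-6-ene bromoacetal (2-bromo-1-ethoxyethyl ether on O8) | C=C[C@@]1(C)[C@H](C(=C)CO[Si](C)(C)C(C)(C)C)C=C[C@H](OC(CBr)OCC)[C@@H]1OC(=O)C(C)C
A2 | alternative 1 | cis-fused lactol ethyl ether with free 6-hydroxyl | C=C[C@@]1(C)[C@H](C(=C)CO[Si](C)(C)C(C)(C)C)[C@@H](O)[C@@H]2CC(OCC)O[C@@H]2[C@@H]1OC(=O)C(C)C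
A3 | alternative 2 | 2-methoxy-6-methyl-1,4-benzoquinone | COC1=CC(=O)C=C(C)C1=O
A4 | alternative 2 | (E)-tert-butyldimethyl(penta-2,4-dien-1-yloxy)silane | C=C/C=C/CO[Si](C)(C)C(C)(C)C
A5 | alternative 2 | cis-fused 8-(TBSOCH2)-3-methoxy-4a-methyl-4a,5,8,8a-tetrahydronaphthalene-1,4-dione | C[C@]12CC=C[C@@H](CO[Si](C)(C)C(C)(C)C)[C@H]1C(=O)C=C(OC)C2=O
A6 | alternative 3 | open-chain (Z)-2-(bromomethyl)enoate aldehyde with C5, C6, C9 and C10 in place | C=C[C@](C)([C@@H](OC(=O)C(C)C)C=O)[C@H](C(=C)CO[Si](C)(C)C(C)(C)C)[C@@H](O[Si](C)(C)C(C)(C)C)/C=C(\CBr)C(=O)OC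
A7 | alternative 3 | 6,15-bis-TBS ether of the target (identical with 33) | C=C[C@@]1(C)[C@H](C(=C)CO[Si](C)(C)C(C)(C)C)[C@@H](O[Si](C)(C)C(C)(C)C)[C@@H]2C(=C)C(=O)O[C@@H]2[C@@H]1OC(=O)C(C)C
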